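Whatever is charged stands in some form, so the percentages of all forms in a flask add up to 100. I therefore follow fractions left, not amounts made. A first-order step removes the same fraction of what is left, whatever the charge.

| setting | winter | noon | flask |
|---|---|---|---|
| starting material | 0.42 M | 0.95 M | 0.63 M |
| remark | run made earlier | run made earlier |  |
| time |  |  | 5.0 h |

- winter (time / h: target / %, starting material / %): 0.417: 23.8, 12.9; 0.833: 32.2, 5.0; 1.50: 34.7, 2.3; 3.00: 33.1, 0; 6.00: 24.5, 0.6
- noon (time / h: target / %, starting material / %): 0.417: 23.7, 13.1; 0.833: 39.4, 4.1; 1.50: 49.4, 1.7; 3.00: 46.0, 0; 6.00: 31.0, 1.5

(standard deviation of a reading: 1 percentage point)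

- a reading or a percentage of target counts all its forms, free or not

1. the moment within 5.0 h at which there is most target
2. the amount of target, in percent of the starting material charged, at that time
3. earliest time at which at least nineteen twentieths of that best amount are there
4. latest time at which they still are

At 0.417 h, the winter run has 12.9% of its starting material left and the noon run 13.1%, although the noon charge is about twice the winter charge. Target reads 23.8% and 23.7%, so up to that reading the two runs share one curve in percent. At 0.833 h they part: the noon run reads 39.4% and the winter run 32.2%, a gap of 7.2 percentage points against a scatter of 1 point.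

I read this as a threshold in the concentration of target. Let c* be the highest concentration seen on the shared curve. The noon reading at 0.417 h gives c* = 0.225 M. Dividing c* by the winter peak reading, 34.7%, gives the critical charge Q* = 0.649 M, the charge whose peak on the shared curve just reaches c*.

This flask's charge of 0.63 M lies below Q*, though the margin is thin. So I expect it to follow the winter curve: a best near 34.7% around 1.50 h, with the window asked for opening just after 0.833 h and closing near 3.00 h.

The forecast differs from my reckoning. It gives 42% at 1.9 h, with a window from 1.25 h to 2.8 h, on the ground that “the higher concentration gives more target”.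

The flask gives 35.1% at 1.55 h, with a window from 0.952 h to 2.51 h.

    target ⇌ isomer of the product A (K = 0.180, k = 4.70 × 10⁻⁴ /s)
    target → over-reaction product (k = 6.80 × 10⁻⁵ /s)
    other conformer → isomer of the product A (k = 4.80 × 10⁻⁴ /s)
    starting material ⇌ other conformer (K = 3.10, k = 0.00120 /s)
    crystals ⇌ target, rate k5*(cs5 - [target]) while solid is left; crystals form when [target] > cs5 (solubility = 0.240 M, k = 0.0230 /s)
    target ⇌ isomer of the product B (K = 1.20, k = 0.00130 /s)
    starting material → target (k = 5.70 × 10⁻⁴ /s)

This flask's charge lies under Q* = 0.649 M, its best holds 0.221 M of target, under the saturation concentration 0.24 M, and crystals stand at 0% at the best time. A further flask charged with 1.1 M, above Q*, reaches 56.6% and ends with 22.0% as crystals.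

All runs are calculated for an exercise; scatter was added.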